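**Retrosynthetic overview**

1. Numbering follows tricyclo[5.4.0.0^{2,8}]undecane: C1/C8 are the bridgeheads, C2/C7 the other cyclobutane carbons, C3–C6 the four-carbon bridge (C5 acetoxy, C6 quaternary), C9–C11 the enone bridge, C12 the oxymethylene carbon on C6. Enabling feature: O–C12 and O–C5 flank C6 as a 1,3-diol, so C6 is the α-carbon of a C5 ketone in the seven-membered ring and C12 is a formaldehyde carbon. C6 lies in the local mirror plane of the bicyclo[4.1.1]octane half (C1 and C8 are mirror-related), so its configuration has to come from a catalyst.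
2. C6–C12: catalyst-controlled hydroxymethylation of the tetrasubstituted C5=C6 enol silane with aqueous formaldehyde. The new hydroxyl then directs an anti reduction at C5; esters follow; the enone comes last by oxidation and double-bond migration.
3. Seven-membered ring (formed last): C4–C5 and C5–C6 by radical carbonylation and 7-endo acyl radical cyclisation onto an ethylidenecyclobutane, which also fixes C7–H.
4. Cyclobutane and six-membered ring (formed first, together): intramolecular vinylketene–alkene [2+2] of an acyclic dienoyl chloride. The C11 silyloxy stereocentre controls the face and is erased in the last step.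
5. Chain: asymmetric vinylogous Mukaiyama aldol of an E-enal (from carboalumination of a butynyl silyl ether) with a senecioate dienol silane.

Key step: step 13

Assumption: the catalyst enantiomers written in steps 4 and 13 are taken to deliver the configurations drawn; if either induces the opposite sense, its mirror-image form is used and nothing else changes.

**Route**

Step 1
Reactants: 1 tert-butyl(but-3-yn-1-yloxy)dimethylsilane
Product: 3 (2E)-5-(TBSO)-3-methylpent-2-en-1-ol, via alkenylalane 2 (not isolated)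
Conditions: Me3Al, Cp2ZrCl2 (0.2 equiv), CH2Cl2, 0 °C to rt; then n-BuLi, THF, −78 °C; (CH2O)n, −78 °C to rt
Reagents that add atoms: trimethylaluminium C[Al](C)C; formaldehyde (from paraformaldehyde) C=O
Why: Zirconium-catalysed Negishi carboalumination adds methyl and aluminium syn across the alkyne with methyl on the internal carbon, and the alanate is hydroxymethylated with retention, so the trisubstituted alkene should form as the E isomer only.

Step 2
Reactants: 3 (2E)-5-(TBSO)-3-methylpent-2-en-1-ol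
Product: 4 (2E)-5-(TBSO)-3-methylpent-2-enal
Conditions: MnO2, CH2Cl2, rt
Reagents that add atoms: none
Why: Allylic oxidation with MnO2 should give the enal without touching the silyl ether or the alkene geometry.

Step 3
Reactants: 5 methyl 3-methylbut-2-enoate
Product: 6 tert-butyl[(1-methoxy-3-methylbuta-1,3-dien-1-yl)oxy]dimethylsilane
Conditions: LDA, THF, −78 °C; TBSCl, DMPU, −78 °C to rt
Reagents that add atoms: tert-butyl(chloro)dimethylsilane CC(C)(C)[Si](C)(C)Cl
Why: Kinetic γ-deprotonation and O-silylation of the extended enolate give the silyl dienol ether (silyl ketene acetal formation) needed as the vinylogous nucleophile.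

Step 4
Reactants: 4 (2E)-5-(TBSO)-3-methylpent-2-enal; 6 tert-butyl[(1-methoxy-3-methylbuta-1,3-dien-1-yl)oxy]dimethylsilane
Product: 8 methyl (2E,5R,6E)-9-(TBSO)-5-hydroxy-3,7-dimethylnona-2,6-dienoate, via trichlorosilyl ether 7 (not isolated)
Conditions: SiCl4 (1.1 equiv), (R,R)-N,N'-dimethyl-1,1'-binaphthyl-2,2'-diamine-derived bisphosphoramide (5 mol %), iPr2NEt (10 mol %), CH2Cl2, −78 °C; aqueous work-up
Reagents that add atoms: none
Why: Vinylogous Mukaiyama aldol under Lewis-base-activated SiCl4: the chiral phosphoramide-bound trichlorosilyl cation activates the enal for 1,2-attack by the γ-carbon of 6, the catalyst selects the aldehyde face and so sets the carbinol centre (5R), and the conjugated ester should emerge as the E isomer.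

Step 5
Reactants: 8 methyl (2E,5R,6E)-9-(TBSO)-5-hydroxy-3,7-dimethylnona-2,6-dienoate
Product: 9 methyl (2E,5R,6E)-5-(TBDPSO)-9-(TBSO)-3,7-dimethylnona-2,6-dienoate
Conditions: TBDPSCl, imidazole, DMF, rt
Reagents that add atoms: tert-butyl(chloro)diphenylsilane CC(C)(C)[Si](Cl)(c1ccccc1)c1ccccc1
Why: Standard silylation of the secondary allylic alcohol; the bulky, acid-stable TBDPS ether is orthogonal to the primary TBS ether and is the steering group in step 7.

Step 6
Reactants: 9 methyl (2E,5R,6E)-5-(TBDPSO)-9-(TBSO)-3,7-dimethylnona-2,6-dienoate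
Product: 10 (2E,5R,6E)-5-(TBDPSO)-9-(TBSO)-3,7-dimethylnona-2,6-dienoic acid
Conditions: LiOH, THF/MeOH/H2O, 40 °C; then aq HCl to pH 4, 0 °C
Reagents that add atoms: lithium hydroxide [Li+].[OH-]
Why: Saponification of the methyl ester; both silyl ethers tolerate LiOH and the E-enoate cannot lactonise.

Step 7
Reactants: 10 (2E,5R,6E)-5-(TBDPSO)-9-(TBSO)-3,7-dimethylnona-2,6-dienoic acid
Product: 13 (1S,4R,5S,7S)-4-(TBDPSO)-7-[2-(TBSO)ethyl]-7-methyl-2-methylidenebicyclo[3.1.1]heptan-6-one, via acid chloride 11 (not isolated), via vinylketene 12 (not isolated)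
Conditions: 1-chloro-N,N,2-trimethylprop-1-en-1-amine, CH2Cl2, rt; then slow addition to Et3N, toluene, 110 °C (high dilution)
Reagents that add atoms: none
Why: Loss of HCl from the methyl group cis to the acyl chloride gives the cross-conjugated vinylketene, which closes the cyclobutanone and the six-membered ring at once by thermal intramolecular ketene–alkene [2+2] cycloaddition in the bridged mode (carbonyl carbon to the less substituted alkene carbon); addition is suprafacial on the E-alkene (methyl syn and side chain anti to the three-carbon bridge), and allylic 1,3-strain at the silyloxy stereocentre (C–H in the alkene plane, OTBDPS turned away from the ketene) selects the alkene face and fixes the three ring stereocentres.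

Step 8
Reactants: 13 (1S,4R,5S,7S)-4-(TBDPSO)-7-[2-(TBSO)ethyl]-7-methyl-2-methylidenebicyclo[3.1.1]heptan-6-one
Product: 14 tert-butyl({6-ethylidene-7-[2-(TBSO)ethyl]-7-methyl-2-methylidenebicyclo[3.1.1]heptan-4-yl}oxy)diphenylsilane (ring stereocentres as in 13; E/Z mixture)
Conditions: EtPPh3Br, KHMDS, THF, 0 °C; then 13, 0 to 50 °C
Reagents that add atoms: ethyltriphenylphosphonium bromide CC[P+](c1ccccc1)(c1ccccc1)c1ccccc1.[Br-]
Why: Wittig olefination of the strained, non-enolisable cyclobutanone with an alkoxide-free ylide installs the future C6 and its methyl group; the E/Z ratio does not matter because this carbon is planarised again in step 12.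

Step 9
Reactants: 14 tert-butyl({6-ethylidene-7-[2-(TBSO)ethyl]-7-methyl-2-methylidenebicyclo[3.1.1]heptan-4-yl}oxy)diphenylsilane
Product: 15 2-[4-(TBDPSO)-6-ethylidene-7-methyl-2-methylidenebicyclo[3.1.1]heptan-7-yl]ethan-1-ol (ring stereocentres as in 13; E/Z mixture)
Conditions: PPTS (cat.), MeOH, rt
Reagents that add atoms: none
Why: Acid-catalysed methanolysis should remove the primary TBS ether selectively, the hindered secondary TBDPS ether being far more stable to acid.

Step 10
Reactants: 15 2-[4-(TBDPSO)-6-ethylidene-7-methyl-2-methylidenebicyclo[3.1.1]heptan-7-yl]ethan-1-ol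
Product: 16 tert-butyl{[6-ethylidene-7-(2-iodoethyl)-7-methyl-2-methylidenebicyclo[3.1.1]heptan-4-yl]oxy}diphenylsilane (ring stereocentres as in 13; E/Z mixture)
Conditions: I2, PPh3, imidazole, CH2Cl2, 0 °C
Reagents that add atoms: iodine [I][I]
Why: Appel-type iodination of the primary alcohol through its alkoxyphosphonium salt; no stereocentre is involved.

Step 11
Reactants: 16 tert-butyl{[6-ethylidene-7-(2-iodoethyl)-7-methyl-2-methylidenebicyclo[3.1.1]heptan-4-yl]oxy}diphenylsilane
Product: 17 (11R)-11-(TBDPSO)-2,6-dimethyl-9-methylidenetricyclo[5.4.0.0^{2,8}]undecan-5-one (C6 epimer mixture; C1, C2, C7, C8 as in 25)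
Conditions: CO (80 atm), Bu3SnH (slow addition), AIBN (cat.), benzene, 80 °C, 0.01 M
Reagents that add atoms: carbon monoxide [C-]#[O+]
Why: Radical carbonylation: the primary radical should capture CO faster than it cyclises, and the acyl radical closes the seven-membered ring by 7-endo attack on the less substituted carbon of the exocyclic alkene (the ring carbon is fully substituted, which disfavours 6-exo); the cyclobutyl radical at C7 can only take hydrogen from Bu3SnH on the face that the new ring leaves open, so C7–H is set by the ring fusion while C6 forms as an inconsequential epimer mixture.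

Step 12
Reactants: 17 (11R)-11-(TBDPSO)-2,6-dimethyl-9-methylidenetricyclo[5.4.0.0^{2,8}]undecan-5-one
Product: 18 tert-butyl{[2,6-dimethyl-9-methylidene-5-(trimethylsilyloxy)tricyclo[5.4.0.0^{2,8}]undec-5-en-11-yl]oxy}diphenylsilane (stereocentres as in 17)
Conditions: Me3SiCl, NaI, Et3N, MeCN, rt
Reagents that add atoms: chlorotrimethylsilane C[Si](C)(C)Cl
Why: Equilibrating silylation with Me3SiI formed in the flask should favour the tetrasubstituted enol silane toward C6, the more substituted α-carbon (thermodynamic silyl enol ether formation), and it erases the C6 epimers.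

Step 13
Reactants: 18 tert-butyl{[2,6-dimethyl-9-methylidene-5-(trimethylsilyloxy)tricyclo[5.4.0.0^{2,8}]undec-5-en-11-yl]oxy}diphenylsilane
Product: 19 (6S)-11-(TBDPSO)-6-(hydroxymethyl)-2,6-dimethyl-9-methylidenetricyclo[5.4.0.0^{2,8}]undecan-5-one
Conditions: aq HCHO (5 equiv), Sc(OTf)3 (10 mol %), (R,R)-6,6'-bis(1-hydroxy-2,2-dimethylpropyl)-2,2'-bipyridine (12 mol %), 2,6-di-tert-butylpyridine (20 mol %), DME/H2O 9:1, −20 °C
Reagents that add atoms: formaldehyde C=O
Why: Mukaiyama aldol (hydroxymethylation) of a silyl enol ether with aqueous formaldehyde under chiral Lewis-acid catalysis, the closest known reaction type being the scandium–bipyridine-catalysed hydroxymethylation of tetrasubstituted ketone enol silanes: the complex binds and activates formaldehyde, the enol silane attacks through C6 in an open transition state, and silyl transfer to water releases the catalyst. No ring is closed; the step makes the C6–C12 bond, the quaternary stereocentre C6 and the C12 oxygen in one operation. Because C6 lies in the local mirror plane of the bicyclo[4.1.1]octane half (C2, C7 and C3–C6 in the plane, C1 and C8 presenting equivalent C–H bonds to its two faces), the substrate offers almost no bias and the ligand decides the face (catalyst control), attack from the C8 side being required. Regiochemistry is fixed by the position of the enol silane double bond. The chemoselectivity needed is reaction at the enol silane and not at the C9 methylidene (ene or Prins pathway) or the silyl ether; it should be secured by the far higher nucleophilicity of the enol silane and the attenuated Lewis acidity of the aqueous scandium catalyst at −20 °C.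

Step 14
Reactants: 19 (6S)-11-(TBDPSO)-6-(hydroxymethyl)-2,6-dimethyl-9-methylidenetricyclo[5.4.0.0^{2,8}]undecan-5-one
Product: 20 (5R,6S)-11-(TBDPSO)-6-(hydroxymethyl)-2,6-dimethyl-9-methylidenetricyclo[5.4.0.0^{2,8}]undecan-5-ol
Conditions: Me4NBH(OAc)3, MeCN/AcOH 1:1, −30 °C
Reagents that add atoms: none
Why: Evans–Saksena reduction: the primary hydroxyl exchanges onto boron and delivers hydride intramolecularly to the ketone face syn to the hydroxymethyl arm, which should give the anti 1,3-diol with the C5 hydroxyl trans to C12 (5R).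

Step 15
Reactants: 20 (5R,6S)-11-(TBDPSO)-6-(hydroxymethyl)-2,6-dimethyl-9-methylidenetricyclo[5.4.0.0^{2,8}]undecan-5-ol
Product: 21 [(5R,6S)-11-(TBDPSO)-5-hydroxy-2,6-dimethyl-9-methylidenetricyclo[5.4.0.0^{2,8}]undecan-6-yl]methyl (2Z)-2-methylbut-2-enoate
Conditions: angelic acid, 2,4,6-trichlorobenzoyl chloride, Et3N, toluene, rt; then 20, toluene, 80 °C
Reagents that add atoms: angelic acid C/C=C(/C)C(=O)O
Why: Yamaguchi-type mixed-anhydride acylation; the primary hydroxyl should react much faster than the hindered secondary one, and DMAP-free heating is chosen to avoid isomerisation of the Z double bond to the tiglate.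

Step 16
Reactants: 21 [(5R,6S)-11-(TBDPSO)-5-hydroxy-2,6-dimethyl-9-methylidenetricyclo[5.4.0.0^{2,8}]undecan-6-yl]methyl (2Z)-2-methylbut-2-enoate
Product: 22 [(5R,6S)-5-acetyloxy-11-(TBDPSO)-2,6-dimethyl-9-methylidenetricyclo[5.4.0.0^{2,8}]undecan-6-yl]methyl (2Z)-2-methylbut-2-enoate
Conditions: Ac2O, DMAP (cat.), pyridine, rt
Reagents that add atoms: acetic anhydride CC(=O)OC(C)=O
Why: DMAP-catalysed acetylation of the remaining hindered secondary alcohol.

Step 17
Reactants: 22 [(5R,6S)-5-acetyloxy-11-(TBDPSO)-2,6-dimethyl-9-methylidenetricyclo[5.4.0.0^{2,8}]undecan-6-yl]methyl (2Z)-2-methylbut-2-enoate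
Product: 23 [(5R,6S)-5-acetyloxy-11-hydroxy-2,6-dimethyl-9-methylidenetricyclo[5.4.0.0^{2,8}]undecan-6-yl]methyl (2Z)-2-methylbut-2-enoate
Conditions: Bu4NF, AcOH, THF, rt
Reagents that add atoms: none
Why: Fluoride cleavage of the TBDPS ether, buffered with acetic acid so that the two esters should neither migrate nor hydrolyse.

Step 18
Reactants: 23 [(5R,6S)-5-acetyloxy-11-hydroxy-2,6-dimethyl-9-methylidenetricyclo[5.4.0.0^{2,8}]undecan-6-yl]methyl (2Z)-2-methylbut-2-enoate
Product: 25 [(1S,2S,5R,6S,7R,8S)-5-acetyloxy-2,6,9-trimethyl-11-oxotricyclo[5.4.0.0^{2,8}]undec-9-en-6-yl]methyl (2Z)-2-methylbut-2-enoate, via deconjugated enone 24 (not isolated)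
Conditions: (n-Pr4N)RuO4 (5 mol %), NMO, 4 Å MS, CH2Cl2, rt; then Et3N, rt
Reagents that add atoms: none
Why: Ley–Griffith oxidation gives the β,γ-unsaturated ketone, whose exocyclic double bond should move into conjugation on mild base treatment (γ-protonation of the dienolate; the bridgehead α-carbon cannot enolise); this erases the C11 stereocentre that carried the absolute configuration.

**Compound list**

1 | tert-butyl(but-3-yn-1-yloxy)dimethylsilane | C#CCCO[Si](C)(C)C(C)(C)C | starting material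
2 | [(1E)-4-(TBSO)-2-methylbut-1-en-1-yl]dimethylalane | C[Al](C)/C=C(\C)CCO[Si](C)(C)C(C)(C)C | intermediate
3 | (2E)-5-(TBSO)-3-methylpent-2-en-1-ol | OC/C=C(\C)CCO[Si](C)(C)C(C)(C)C | intermediate
4 | (2E)-5-(TBSO)-3-methylpent-2-enal | O=C/C=C(\C)CCO[Si](C)(C)C(C)(C)C | intermediate
5 | methyl 3-methylbut-2-enoate | COC(=O)C=C(C)C | starting material
6 | tert-butyl[(1-methoxy-3-methylbuta-1,3-dien-1-yl)oxy]dimethylsilane | COC(O[Si](C)(C)C(C)(C)C)=CC(C)=C | intermediate
7 | methyl (2E,5R,6E)-9-(TBSO)-3,7-dimethyl-5-(trichlorosilyloxy)nona-2,6-dienoate | COC(=O)/C=C(\C)C[C@@H](O[Si](Cl)(Cl)Cl)/C=C(\C)CCO[Si](C)(C)C(C)(C)C | intermediate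
8 | methyl (2E,5R,6E)-9-(TBSO)-5-hydroxy-3,7-dimethylnona-2,6-dienoate | COC(=O)/C=C(\C)C[C@@H](O)/C=C(\C)CCO[Si](C)(C)C(C)(C)C | intermediate
9 | methyl (2E,5R,6E)-5-(TBDPSO)-9-(TBSO)-3,7-dimethylnona-2,6-dienoate | COC(=O)/C=C(\C)C[C@@H](O[Si](c1ccccc1)(c1ccccc1)C(C)(C)C)/C=C(\C)CCO[Si](C)(C)C(C)(C)C | intermediate
10 | (2E,5R,6E)-5-(TBDPSO)-9-(TBSO)-3,7-dimethylnona-2,6-dienoic acid | OC(=O)/C=C(\C)C[C@@H](O[Si](c1ccccc1)(c1ccccc1)C(C)(C)C)/C=C(\C)CCO[Si](C)(C)C(C)(C)C | intermediate
11 | (2E,5R,6E)-5-(TBDPSO)-9-(TBSO)-3,7-dimethylnona-2,6-dienoyl chloride | ClC(=O)/C=C(\C)C[C@@H](O[Si](c1ccccc1)(c1ccccc1)C(C)(C)C)/C=C(\C)CCO[Si](C)(C)C(C)(C)C | intermediate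
12 | (5R,6E)-5-(TBDPSO)-9-(TBSO)-7-methyl-3-methylidenenona-1,6-dien-1-one | O=C=CC(=C)C[C@@H](O[Si](c1ccccc1)(c1ccccc1)C(C)(C)C)/C=C(\C)CCO[Si](C)(C)C(C)(C)C | intermediate
13 | (1S,4R,5S,7S)-4-(TBDPSO)-7-[2-(TBSO)ethyl]-7-methyl-2-methylidenebicyclo[3.1.1]heptan-6-one | O=C1[C@H]2C(=C)C[C@@H](O[Si](c3ccccc3)(c3ccccc3)C(C)(C)C)[C@@H]1[C@@]2(C)CCO[Si](C)(C)C(C)(C)C | intermediate
14 | tert-butyl({6-ethylidene-7-[2-(TBSO)ethyl]-7-methyl-2-methylidenebicyclo[3.1.1]heptan-4-yl}oxy)diphenylsilane (E/Z mixture) | CC=C1[C@H]2C(=C)C[C@@H](O[Si](c3ccccc3)(c3ccccc3)C(C)(C)C)[C@@H]1[C@@]2(C)CCO[Si](C)(C)C(C)(C)C | intermediate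
15 | 2-[4-(TBDPSO)-6-ethylidene-7-methyl-2-methylidenebicyclo[3.1.1]heptan-7-yl]ethan-1-ol (E/Z mixture) | CC=C1[C@H]2C(=C)C[C@@H](O[Si](c3ccccc3)(c3ccccc3)C(C)(C)C)[C@@H]1[C@@]2(C)CCO | intermediate
16 | tert-butyl{[6-ethylidene-7-(2-iodoethyl)-7-methyl-2-methylidenebicyclo[3.1.1]heptan-4-yl]oxy}diphenylsilane (E/Z mixture) | CC=C1[C@H]2C(=C)C[C@@H](O[Si](c3ccccc3)(c3ccccc3)C(C)(C)C)[C@@H]1[C@@]2(C)CCI | intermediate
17 | (11R)-11-(TBDPSO)-2,6-dimethyl-9-methylidenetricyclo[5.4.0.0^{2,8}]undecan-5-one (C6 epimers) | CC1[C@@H]2[C@H]3C(=C)C[C@@H](O[Si](c4ccccc4)(c4ccccc4)C(C)(C)C)[C@@H]2[C@@]3(C)CCC1=O | intermediate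
18 | tert-butyl{[2,6-dimethyl-9-methylidene-5-(trimethylsilyloxy)tricyclo[5.4.0.0^{2,8}]undec-5-en-11-yl]oxy}diphenylsilane | C[Si](C)(C)OC1=C(C)[C@@H]2[C@H]3C(=C)C[C@@H](O[Si](c4ccccc4)(c4ccccc4)C(C)(C)C)[C@@H]2[C@@]3(C)CC1 | intermediate
19 | (6S)-11-(TBDPSO)-6-(hydroxymethyl)-2,6-dimethyl-9-methylidenetricyclo[5.4.0.0^{2,8}]undecan-5-one | OC[C@]1(C)[C@@H]2[C@H]3C(=C)C[C@@H](O[Si](c4ccccc4)(c4ccccc4)C(C)(C)C)[C@@H]2[C@@]3(C)CCC1=O | intermediate
20 | (5R,6S)-11-(TBDPSO)-6-(hydroxymethyl)-2,6-dimethyl-9-methylidenetricyclo[5.4.0.0^{2,8}]undecan-5-ol | OC[C@]1(C)[C@@H]2[C@H]3C(=C)C[C@@H](O[Si](c4ccccc4)(c4ccccc4)C(C)(C)C)[C@@H]2[C@@]3(C)CC[C@H]1O | intermediate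
21 | [(5R,6S)-11-(TBDPSO)-5-hydroxy-2,6-dimethyl-9-methylidenetricyclo[5.4.0.0^{2,8}]undecan-6-yl]methyl (2Z)-2-methylbut-2-enoate | C/C=C(/C)C(=O)OC[C@]1(C)[C@@H]2[C@H]3C(=C)C[C@@H](O[Si](c4ccccc4)(c4ccccc4)C(C)(C)C)[C@@H]2[C@@]3(C)CC[C@H]1O | intermediate
22 | [(5R,6S)-5-acetyloxy-11-(TBDPSO)-2,6-dimethyl-9-methylidenetricyclo[5.4.0.0^{2,8}]undecan-6-yl]methyl (2Z)-2-methylbut-2-enoate | C/C=C(/C)C(=O)OC[C@]1(C)[C@@H]2[C@H]3C(=C)C[C@@H](O[Si](c4ccccc4)(c4ccccc4)C(C)(C)C)[C@@H]2[C@@]3(C)CC[C@H]1OC(C)=O | intermediate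
23 | [(5R,6S)-5-acetyloxy-11-hydroxy-2,6-dimethyl-9-methylidenetricyclo[5.4.0.0^{2,8}]undecan-6-yl]methyl (2Z)-2-methylbut-2-enoate | C/C=C(/C)C(=O)OC[C@]1(C)[C@@H]2[C@H]3C(=C)C[C@@H](O)[C@@H]2[C@@]3(C)CC[C@H]1OC(C)=O | intermediate
24 | [(5R,6S)-5-acetyloxy-2,6-dimethyl-9-methylidene-11-oxotricyclo[5.4.0.0^{2,8}]undecan-6-yl]methyl (2Z)-2-methylbut-2-enoate | C/C=C(/C)C(=O)OC[C@]1(C)[C@@H]2[C@H]3C(=C)CC(=O)[C@@H]2[C@@]3(C)CC[C@H]1OC(C)=O | intermediate
25 | [(1S,2S,5R,6S,7R,8S)-5-acetyloxy-2,6,9-trimethyl-11-oxotricyclo[5.4.0.0^{2,8}]undec-9-en-6-yl]methyl (2Z)-2-methylbut-2-enoate | C/C=C(/C)C(=O)OC[C@]1(C)[C@@H]2[C@H]3C(C)=CC(=O)[C@@H]2[C@@]3(C)CC[C@H]1OC(C)=O | target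

**Step count and risks**

Total step count: 18. Longest linear sequence: 17 steps (steps 1, 2 and 4–18 from compound 1; step 3 is a one-step branch).

Steps most likely to fail:

1. Step 13. The risk is poor facial discrimination at C6, since the substrate gives no bias and everything rests on the ligand, together with protodesilylation of the enol silane in the aqueous medium. Fallback, starting from 18: the enol silane is cleaved with MeLi (THF, 0 °C) to the regiodefined lithium enolate, which is treated with monomeric formaldehyde at −78 °C without any chiral control. The two C6 epimers are separated by chromatography; the desired one rejoins the route at 19. The unwanted one, (6R)-11-(TBDPSO)-6-(hydroxymethyl)-2,6-dimethyl-9-methylidenetricyclo[5.4.0.0^{2,8}]undecan-5-one F1, is returned to ketone 17 by retro-aldol loss of formaldehyde (K2CO3, MeOH, rt) and recycled through step 12.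

2. Step 7. The risk is unselective dehydrochlorination (methyl versus methylene γ-position), giving ketene geometries that cannot reach the alkene and oligomerise. Fallback, starting from 9: kinetic deconjugation (LDA, DMPU, THF, −78 °C; then AcOH quench) should give methyl (5R,6E)-5-(TBDPSO)-9-(TBSO)-7-methyl-3-methylidenenon-6-enoate F2. Saponification (LiOH, 0 °C) gives (5R,6E)-5-(TBDPSO)-9-(TBSO)-7-methyl-3-methylidenenon-6-enoic acid F3, and 1-chloro-N,N,2-trimethylprop-1-en-1-amine gives (5R,6E)-5-(TBDPSO)-9-(TBSO)-7-methyl-3-methylidenenon-6-enoyl chloride F4. α-Dehydrochlorination of F4 (Et3N, toluene, 110 °C) leads to vinylketene 12 without any regiochemical choice, and the route is rejoined at 13.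

3. Step 11. The risk is reduction or direct cyclisation of the primary alkyl radical before it captures carbon monoxide. Fallback, starting from 16: iodine–lithium exchange and carboxylation (t-BuLi, Et2O/pentane, −78 °C; CO2) should give 3-[4-(TBDPSO)-6-ethylidene-7-methyl-2-methylidenebicyclo[3.1.1]heptan-7-yl]propanoic acid F5. PhSeSePh and PBu3 convert it into Se-phenyl 3-[4-(TBDPSO)-6-ethylidene-7-methyl-2-methylidenebicyclo[3.1.1]heptan-7-yl]propaneselenoate F6. Bu3SnH and AIBN (benzene, 80 °C, high dilution) then generate the acyl radical directly, with no alkyl-radical stage and no CO pressure, and the route is rejoined at 17.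

Further compounds
F1 | step 13 | (6R)-11-(TBDPSO)-6-(hydroxymethyl)-2,6-dimethyl-9-methylidenetricyclo[5.4.0.0^{2,8}]undecan-5-one | OC[C@@]1(C)[C@@H]2[C@H]3C(=C)C[C@@H](O[Si](c4ccccc4)(c4ccccc4)C(C)(C)C)[C@@H]2[C@@]3(C)CCC1=O
F2 | step 7 | methyl (5R,6E)-5-(TBDPSO)-9-(TBSO)-7-methyl-3-methylidenenon-6-enoate | COC(=O)CC(=C)C[C@@H](O[Si](c1ccccc1)(c1ccccc1)C(C)(C)C)/C=C(\C)CCO[Si](C)(C)C(C)(C)C
F3 | step 7 | (5R,6E)-5-(TBDPSO)-9-(TBSO)-7-methyl-3-methylidenenon-6-enoic acid | OC(=O)CC(=C)C[C@@H](O[Si](c1ccccc1)(c1ccccc1)C(C)(C)C)/C=C(\C)CCO[Si](C)(C)C(C)(C)C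
F4 | step 7 | (5R,6E)-5-(TBDPSO)-9-(TBSO)-7-methyl-3-methylidenenon-6-enoyl chloride | ClC(=O)CC(=C)C[C@@H](O[Si](c1ccccc1)(c1ccccc1)C(C)(C)C)/C=C(\C)CCO[Si](C)(C)C(C)(C)C
F5 | step 11 | 3-[4-(TBDPSO)-6-ethylidene-7-methyl-2-methylidenebicyclo[3.1.1]heptan-7-yl]propanoic acid | CC=C1[C@H]2C(=C)C[C@@H](O[Si](c3ccccc3)(c3ccccc3)C(C)(C)C)[C@@H]1[C@@]2(C)CCC(=O)O
F6 | step 11 | Se-phenyl 3-[4-(TBDPSO)-6-ethylidene-7-methyl-2-methylidenebicyclo[3.1.1]heptan-7-yl]propaneselenoate | CC=C1[C@H]2C(=C)C[C@@H](O[Si](c3ccccc3)(c3ccccc3)C(C)(C)C)[C@@H]1[C@@]2(C)CCC(=O)[Se]c1ccccc1
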